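The vessel is closed, stirred and held at one temperature. The steps thought possible are that substrate and other conformer interconvert, substrate gives target, other conformer gives isomer of the product, target and isomer interconvert, and target goes on to over-reaction product.

| flask | substrate | other conformer | remark | time |
|---|---|---|---|---|
| Saturday's | 1.3 M | 0.10 equiv | run made earlier |  |
| Sunday's | 3 M | 0.10 equiv | run made earlier |  |
| flask | 2.0 M | 0.100 equiv |  | 80 min |

| run | time / min | isomer of the product / % | target / % |
|---|---|---|---|
| Saturday's | 10.0 | 41.3 | 0.3 |
| Saturday's | 20.0 | 35.8 | 0.7 |
| Saturday's | 30.0 | 31.1 | 0.7 |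
| Saturday's | 40.0 | 22.9 | 0 |
| Saturday's | 50.0 | 19.8 | 0 |
| Saturday's | 60.0 | 17.4 | 0 |
| Sunday's | 3.00 | 47.3 | 6.7 |
| Sunday's | 10.0 | 42.2 | 1.1 |
| Sunday's | 20.0 | 34.3 | 2.3 |
| Sunday's | 30.0 | 29.1 | 1.7 |
| Sunday's | 40.0 | 24.5 | 0.4 |
| Sunday's | 50.0 | 21.8 | 0 |
| Sunday's | 60.0 | 17.4 | 0.2 |

(readings scatter by 1 percentage point)

- steps thought possible: substrate <-> other conformer; substrate -> target; other conformer -> isomer of the product; target <-> isomer of the product; target -> over-reaction product

1. share of isomer of the product in isomer of the product plus target at 2.5 s
2. share of isomer of the product in isomer of the product plus target at 1.5 min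
3. share of isomer of the product in isomer of the product plus target at 80 min
4. which of isomer of the product and target there is more of at 80 min

Saturday's isomer reads 17.4% at 60.0 min and Sunday's reads 17.4%, though the charges were 1.3 M and 3 M, so I treat the late decline as first order and carry it to this flask at 2.0 M. Sunday's isomer falls at 0.0177 min⁻¹, and among the possible steps its one way out is through target.

My bench rule is that an intermediate which drains much faster than its feed declines sits near its feed divided by its loss constant, a quasi-steady state. I call the constant target-to-isomer ratio this leaves the hold-up ratio. Late target readings such as 0.4% lie under a scatter of 1 percentage point, so I pool both runs from 20.0 min on and get 0.0236. Dividing the isomer's decline by this ratio gives target a half-life of 0.924 min, which is far shorter than 80 min. So I expect a share of 97.7% at 80 min, with more isomer than target.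

The rule has a border. Sunday's ratio at 3.00 min reads 0.142, which is 6.00 times the hold-up ratio, while at 10.0 min it reads 0.0261. Both 2.5 s and 1.5 min fall before that border, so I give no number for them.

For 2.5 s, 1.5 min and 80 min in turn, the forecast gives shares of 55% (from 40% to 85%), 75% (from 62% to 86%) and 97.8% (from 95.5% to 99.5%), with isomer of the product ahead at 80 min. Of the earliest time it says “this is poorly constrained”.

In the same order, the flask gives 46.6%, 67.9% and 97.6%, with isomer of the product ahead at 80 min.

    substrate ⇌ other conformer (K = 0.160, k = 0.0820 s⁻¹)
    substrate → target (k = 0.0380 s⁻¹)
    other conformer → isomer of the product (k = 0.312 s⁻¹)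
    target ⇌ isomer of the product (K = 1.80, k = 5.36 × 10⁻⁴ s⁻¹)
    target → over-reaction product (k = 0.0117 s⁻¹)

In this flask at 2.75 min, target is made at 0.0778 of the rate at which it is used up, each step taken net. At 80.0 min that figure is higher, at 0.976. The hold-up ratio times this flask's 12.6% of isomer at 80.0 min gives 0.298% of target, and the flask holds 0.314%. In a neighbour flask with 0.0250 equiv of other conformer, the ratio times its 12.3% of isomer at 80.0 min gives 0.290%, and that flask holds 0.306%.

(All runs stem from a simulated flask for an exercise; scatter was added.)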